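I read this flask at 0.50 s, 30 s and 30 min. The eta run is this same flask, followed up to 12.0 min; delta is an earlier run at twice its charge.

| setting | eta | delta | flask |
|---|---|---|---|
| starting material | 0.50 M | 1 M | 0.50 M |
| remark | the very flask that is asked about, followed so far | run made earlier |  |
| time |  |  | 30 min |

- eta (time / min: isomer of the product / %, target / %): 1.00: 21.5, 74.9; 1.33: 18.6, 78.3; 2.00: 15.0, 82.3; 3.00: 10.3, 86.2; 5.00: 6.0, 91.5; 8.00: 4.1, 92.8; 12.0: 4.2, 93.6
- delta (time / min: isomer of the product / %, target / %): 4.00: 6.8, 91.1; 8.00: 2.4, 95.6; 12.0: 1.8, 96.5; 15.0: 1.9, 96.3; 20.0: 1.6, 96.4; 25.0: 1.8, 96.6; 30.0: 1.4, 97.2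

(scatter of a reading: 0.3 percentage points)

1. share of isomer of the product in isomer of the product plus target at 0.50 s
2. share of isomer of the product in isomer of the product plus target at 30 s
3. share of isomer of the product in isomer of the product plus target at 30 min

- a reading or a percentage of target counts all its forms, free or not

I start with the main step alone: starting material splits into target and isomer of the product, which gives one flat share, the kinetic one (kinetic control). The eta share is 22.3% at 1.00 min. But it is 10.7% at 3.00 min, so a flat share will not do.

Next I add a floor. The last readings of eta average 4.15% of the charge and those of delta 1.70%. As concentrations they are 20.7 mM and 17.0 mM, which stand closer together than the percentages, so I replace each late curve by its mean and take the mean of the two: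

[isomer of the product] at the plateau = mean of 20.7 mM and 17.0 mM = 18.9 mM

This plateau concentration is my carried quantity. Divided by the charge and by the last eta sum of isomer and target, 97.8%, it gives:

share at 30 min = 3.86%

The gap between the two means moves this by 0.38 percentage points either way.

Last I add the decay of the excess over that floor, read from the two eta shares:

k = 0.498 min⁻¹

Run backwards, it lifts the share to 27.5% at 30 s and 34.1% at 0.50 s. Both times lie before the first eta reading, so both values are stretches.

The forecast says 35%, 28% and 3.9%, and holds that “the plateau depends on concentration, perhaps through target aggregation or precipitation”.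

The flask gives 30.9%, 27.0% and 3.58%, and the forecast held at each time.

    target ⇌ isomer of the product (k = 0.00147 s⁻¹)
    starting material ⇌ dormant form (K = 4.00, k = 0.00349 s⁻¹)
    starting material ⇌ isomer of the product (K = 6.70, k = 0.0695 s⁻¹)
    starting material ⇌ target (K = 3.77, k = 0.157 s⁻¹)
    crystals ⇌ target, rate k5*(cs5 - [target]) while solid is left; crystals form when [target] > cs5 (solubility = 9.80 mM, k = 0.672 s⁻¹)

At 30.0 min this flask holds isomer of the product at 3.48% of its charge, which is 17.4 mM, beside crystals at 91.9%. A neighbouring flask charged at 0.20 M, with the rest held, takes the same reckoning: 18.9 mM over that charge and over 97.8% gives a share of 9.66%. That flask holds crystals at 80.6% and isomer of the product at 8.68% of its charge, and its share at 30 min is 9.22%.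

(The numbers in the tables were generated by integration with constants of no real substance; the scatter is artificial.)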